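The target is (R)-1-(3-hydroxy-5-methoxyphenyl)heptadecan-2-ol (at C2: OH > CH2Ar > C15H31 > H). The retrosynthesis cuts, in order: phenol O–Si, C2–O (back to C2–B), C2–C3 (main cut), ester O–C2, aryl–C1 (to an aryl bromide and ethylene oxide), and the chain C–B (to 1-pentadecene).
In the forward direction no ring is formed. The benzene ring is bought as 3-bromo-5-methoxyphenol and first receives its two-carbon arm C1–C2. The C15 chain is joined last, at C2, as pentadecyl-Bpin.
The enabling feature is that C2 is the only oxygen-bearing sp3 carbon, flanked by two CH2 groups: benzylic C1 on the 1,3,5-substituted benzene ring, and C3. In the precursor C2 is an O–CH2 group with two enantiotopic hydrogens. Its oxygen, as a hindered benzoate, first directs lithiation and then leaves.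
In the key event C2 (an α-oxy-organolithium of reversed polarity) and C3 (an alkylboron) both enter as donor carbons. Boron ties them together, a 1,2-metallate shift forms C2–C3, and boron is then exchanged for OH.
The stereocentre is set in the key step by (+)-sparteine, which removes the pro-R hydrogen. It is carried to (R) by retention (borylation), inversion (1,2-shift) and retention (oxidation).
Key step: step 5

Remark: locants follow heptadecane numbering (C1 benzylic CH2, C2 carbinol carbon, C3 first CH2 of the C15 chain). (+)-Sparteine, 3-bromo-5-methoxyphenol and 1-pentadecene are taken as commercial.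

Step 1
Reactants: 1 3-bromo-5-methoxyphenol
Product: 2 (3-bromo-5-methoxyphenoxy)triisopropylsilane
Conditions: TIPSCl, imidazole, DMF, rt
Reagents that add atoms: triisopropylsilyl chloride, CC(C)[Si](Cl)(C(C)C)C(C)C
Why: Standard imidazole-promoted O-silylation of a phenol; the bulky, non-coordinating TIPS ether is chosen because it withstands Mg(0), ArMgBr and s-BuLi and shields the ring C–H between the two oxygens in step 5.

Step 2
Reactants: 2 (3-bromo-5-methoxyphenoxy)triisopropylsilane
Product: 4 2-[3-methoxy-5-(triisopropylsilyloxy)phenyl]ethanol, via arylmagnesium bromide 3 (not isolated)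
Conditions: Mg, THF, reflux; then CuI (10 mol %), ethylene oxide (THF solution), −30 °C → rt; aqueous work-up
Reagents that add atoms: ethylene oxide, C1CO1; magnesium, [Mg] (kept only in 3)
Why: Copper(I)-catalysed SN2 ring opening of ethylene oxide by an aryl Grignard reagent is the standard two-carbon hydroxyethylation of an arene and installs C1 and C2 at once, while OMe and OTIPS are inert to the organomagnesium species.

Step 3
Reactants: 4 2-[3-methoxy-5-(triisopropylsilyloxy)phenyl]ethanol
Product: 5 2-[3-methoxy-5-(triisopropylsilyloxy)phenyl]ethyl 2,4,6-triisopropylbenzoate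
Conditions: 2,4,6-triisopropylbenzoic acid, PPh3, DIAD, THF, 0 °C → rt
Reagents that add atoms: 2,4,6-triisopropylbenzoic acid, CC(C)c1cc(C(C)C)c(C(=O)O)c(C(C)C)c1
Why: Mitsunobu esterification, in which the carboxylate displaces the oxyphosphonium group at the unhindered primary carbon C2, so the blocked carbonyl group of the acid never has to be attacked and the neutral conditions leave the aryl silyl ether untouched.

Step 4
Reactants: 6 1-pentadecene
Product: 7 2-pentadecyl-4,4,5,5-tetramethyl-1,3,2-dioxaborolane (pentadecyl-Bpin)
Conditions: HBpin, [Ir(cod)Cl]2 (cat.), dppm (cat.), CH2Cl2, rt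
Reagents that add atoms: pinacolborane, CC1(C)OBOC1(C)C
Why: Iridium-catalysed hydroboration of a terminal alkene by pinacolborane places boron on the terminal carbon (anti-Markovnikov) and gives the stable primary boronic ester in a pure addition.

Step 5
Reactants: 5 2-[3-methoxy-5-(triisopropylsilyloxy)phenyl]ethyl 2,4,6-triisopropylbenzoate; 7 pentadecyl-Bpin
Product: 11 (R)-1-[3-methoxy-5-(triisopropylsilyloxy)phenyl]heptadecan-2-ol, via (R)-α-lithiated benzoate 8 (not isolated), via lithium boronate complex 9 (not isolated), via (R)-secondary boronic ester 10 (not isolated)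
Conditions: (+)-sparteine (1.2 equiv), s-BuLi (1.1 equiv), Et2O, −78 °C, 5 h; 7 (1.3 equiv), −78 °C, 1 h, then → rt and 35 °C; then THF, 2 M NaOH/30 % H2O2, 0 °C, short contact
Reagents that add atoms: hydrogen peroxide, OO; sec-butyllithium, [Li]C(C)CC (its lithium is kept only in 8 and 9)
Why: The s-BuLi/(+)-sparteine complex binds to the benzoate C=O of 5 and removes the pro-R hydrogen of the O–CH2 group, giving the configurationally stable (R)-α-oxy-organolithium 8, so the carbinol carbon is used with reversed (donor) polarity. Compound 8 adds to the empty boron orbital of 7 with retention to give boronate 9, in which two donor carbons sit on one boron; on warming, the pentadecyl group migrates from B to C2 antiperiplanar to the departing triisopropylbenzoate, with inversion at C2, and this 1,2-metallate shift forms the C2–C3 bond of (R)-10. Alkaline H2O2 then replaces boron by OH with retention, so the hydroxyl oxygen of 11 comes from the peroxide while the original oxygen leaves with the benzoate. The closest known reaction type is lithiation–borylation, a reagent-controlled Matteson-type homologation of a primary alkyl pinacol boronic ester by a Hoppe-type lithiated primary carbamate or triisopropylbenzoate, and no ring is closed. The single stereocentre is controlled by the diamine alone, since (−)-sparteine takes the pro-S hydrogen and (+)-sparteine therefore the pro-R one, and every later event is stereospecific. The step needs α-lithiation in preference to attack on the ester C=O, to benzylic deprotonation with elimination at C1 and to ring lithiation: the two ortho isopropyl groups block the carbonyl, the complex-induced proximity effect places the base at the O–CH2 group, the bulky non-coordinating OTIPS group shields the ring C–H between the two oxygens, and a lone OMe is only a weak director at −78 °C in Et2O.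

Step 6
Reactants: 11 (R)-1-[3-methoxy-5-(triisopropylsilyloxy)phenyl]heptadecan-2-ol
Product: 12 (R)-1-(3-hydroxy-5-methoxyphenyl)heptadecan-2-ol
Conditions: TBAF, AcOH (1:1), THF, 0 °C → rt
Reagents that add atoms: none
Why: Fluoride-induced cleavage of the aryl silyl ether, driven by the strong Si–F bond and the good phenoxide leaving group, is fast under acetic acid buffering and touches neither the secondary alcohol and its stereocentre nor the methyl ether.

Compound list
1 | 3-bromo-5-methoxyphenol | COc1cc(O)cc(Br)c1 | starting material
2 | (3-bromo-5-methoxyphenoxy)triisopropylsilane | COc1cc(Br)cc(O[Si](C(C)C)(C(C)C)C(C)C)c1 | intermediate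
3 | [3-methoxy-5-(triisopropylsilyloxy)phenyl]magnesium bromide | COc1cc([Mg]Br)cc(O[Si](C(C)C)(C(C)C)C(C)C)c1 | intermediate
4 | 2-[3-methoxy-5-(triisopropylsilyloxy)phenyl]ethanol | COc1cc(CCO)cc(O[Si](C(C)C)(C(C)C)C(C)C)c1 | intermediate
5 | 2-[3-methoxy-5-(triisopropylsilyloxy)phenyl]ethyl 2,4,6-triisopropylbenzoate | COc1cc(CCOC(=O)c2c(C(C)C)cc(C(C)C)cc2C(C)C)cc(O[Si](C(C)C)(C(C)C)C(C)C)c1 | intermediate
6 | 1-pentadecene | CCCCCCCCCCCCCC=C | starting material
7 | 2-pentadecyl-4,4,5,5-tetramethyl-1,3,2-dioxaborolane | CCCCCCCCCCCCCCCB1OC(C)(C)C(C)(C)O1 | intermediate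
8 | (R)-1-lithio-2-[3-methoxy-5-(triisopropylsilyloxy)phenyl]ethyl 2,4,6-triisopropylbenzoate | [Li][C@@H](OC(=O)c1c(C(C)C)cc(C(C)C)cc1C(C)C)Cc1cc(O[Si](C(C)C)(C(C)C)C(C)C)cc(OC)c1 | intermediate
9 | lithium (R)-boronate complex of 8 and 7 (boron carries pinacolato, pentadecyl and the α-benzoyloxy carbon C2) | [Li+].CCCCCCCCCCCCCCC[B-]1(OC(C)(C)C(C)(C)O1)[C@@H](OC(=O)c1c(C(C)C)cc(C(C)C)cc1C(C)C)Cc1cc(O[Si](C(C)C)(C(C)C)C(C)C)cc(OC)c1 | intermediate
10 | (R)-2-{1-[3-methoxy-5-(triisopropylsilyloxy)phenyl]heptadecan-2-yl}-4,4,5,5-tetramethyl-1,3,2-dioxaborolane | CCCCCCCCCCCCCCC[C@@H](B1OC(C)(C)C(C)(C)O1)Cc1cc(O[Si](C(C)C)(C(C)C)C(C)C)cc(OC)c1 | intermediate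
11 | (R)-1-[3-methoxy-5-(triisopropylsilyloxy)phenyl]heptadecan-2-ol | CCCCCCCCCCCCCCC[C@@H](O)Cc1cc(O[Si](C(C)C)(C(C)C)C(C)C)cc(OC)c1 | intermediate
12 | (R)-1-(3-hydroxy-5-methoxyphenyl)heptadecan-2-ol | CCCCCCCCCCCCCCC[C@@H](O)Cc1cc(O)cc(OC)c1 | target

Total step count: 6. Longest linear sequence: 5 (steps 1, 2, 3, 5, 6).

Steps most likely to fail

1. Step 5. The base may take a benzylic hydrogen at C1, followed by loss of benzoate (elimination), or a ring hydrogen, instead of the O–CH2 hydrogen. Imperfect discrimination of the enantiotopic hydrogens would lower the enantiomeric purity. Partial loss of the silyl group in alkaline peroxide would only anticipate step 6. The fallback makes the same C2–C3 bond by catalytic asymmetric carbonyl addition. It sets out from 4 and 6 and returns at 11.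
 - Buffered Dess–Martin oxidation of 4 (CH2Cl2, NaHCO3, 0 °C) should give 2-[3-methoxy-5-(triisopropylsilyloxy)phenyl]acetaldehyde F1.
 - Hydroboration of 6 with Et2BH should give diethyl(pentadecyl)borane F2.
 - Boron–zinc exchange of F2 with neat Et2Zn, with the volatiles removed in vacuo, should give dipentadecylzinc F3.
 - Addition of F3 to F1 with Ti(OiPr)4 and catalytic (1S,2S)-1,2-bis(trifluoromethanesulfonamido)cyclohexane (toluene, −20 °C) should give 11. The ligand antipode is chosen by analogy with the established facial preference of this catalyst.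

2. Step 2. Magnesium insertion may be slow, biaryl coupling may compete, and bromide may open ethylene oxide in place of the aryl group. The fallback sets out from 2 and returns at 4.
 - Negishi-type coupling of 2 with the Reformatsky reagent (2-tert-butoxy-2-oxoethyl)zinc bromide (Pd(dba)2, QPhos, THF, rt) should give tert-butyl 2-[3-methoxy-5-(triisopropylsilyloxy)phenyl]acetate F4.
 - DIBAL-H (CH2Cl2, −78 → 0 °C) should reduce F4 to 4.

3. Step 3. The activated 2-arylethyl oxyphosphonium species may eliminate towards the styrene, capture by the bulky carboxylate may be slow, and removal of the phosphorus and hydrazine residues may be tedious. The fallback sets out from 4 and returns at 5. It keeps the C2–O bond and acylates at oxygen with 2,4,6-triisopropylbenzoyl chloride (pyridine, DMAP, 1,2-dichloroethane, 80 °C), which reacts through its acylium-like character. No new compound is made on the way.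

Further compounds
F1 | step 5 | 2-[3-methoxy-5-(triisopropylsilyloxy)phenyl]acetaldehyde | COc1cc(CC=O)cc(O[Si](C(C)C)(C(C)C)C(C)C)c1
F2 | step 5 | diethyl(pentadecyl)borane | CCCCCCCCCCCCCCCB(CC)CC
F3 | step 5 | dipentadecylzinc | CCCCCCCCCCCCCCC[Zn]CCCCCCCCCCCCCCC
F4 | step 2 | tert-butyl 2-[3-methoxy-5-(triisopropylsilyloxy)phenyl]acetate | COc1cc(CC(=O)OC(C)(C)C)cc(O[Si](C(C)C)(C(C)C)C(C)C)c1
F0 | step 3 | none | none
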